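## Retrosynthetic overview

1. The target comes from bis-silyl ether 27 by fluoride deprotection; the tetrasubstituted enal of 27 is made last, by oxidative 1,3-transposition of the isopropenyl carbinol 26 derived from ring ketone 25.
2. A C(sp3)–C(sp2) B-alkyl Suzuki disconnection between the ring CH2CH2 arm and the trisubstituted alkene gives ring fragment 11 and side-chain vinyl iodide 20.
3. Key bond in 11: the ring-C–CH2 bond of the future hydroxypropyl arm, made by copper-catalysed enantioselective conjugate addition of a propanal homoenolate equivalent (β-zincio acetal 4) to quinone monoketal 2, which desymmetrises it. Enolate methylation, anti-selective vinylation (quaternary carbon), enone reduction and MeLi addition follow.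
4. Fragment 20 comes from geranyl bromide and an alkynyl-dithiane acyl anion, then Ru transfer hydrogenation (carbinol R) and hydrozirconation–iodination (E-alkene).
5. Ring order: the only ring is bought as 2 and no ring is formed; its stereocentres are set in the order CH-propyl (catalyst), quaternary C (substrate), C–OH (substrate).

Assumption: the (R,S,S)-phosphoramidite L [(R)-binaphthol, bis((S)-1-phenylethyl)amine] is taken to give (5S)-6, by analogy with its sense on cyclohex-2-enone; if the dienone responds the other way, the (S,R,R)-ligand is used and nothing else changes.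

## Route

Step 1
Reactants: 1 3,3-diethoxyprop-1-ene (acrolein diethyl acetal); 2 4,4-dimethoxycyclohexa-2,5-dien-1-one
Product: 6 (5S,6S)-5-(3,3-diethoxypropyl)-4,4-dimethoxy-6-methylcyclohex-2-en-1-one, via alkylborane 3 (not isolated), via dialkylzinc 4 (not isolated), via zinc enolate 5 (not isolated)
Conditions: 1, Et2BH (from BH3·SMe2 + 2 BEt3), 0 → 25 °C; Et2Zn, 0 °C, volatiles off in vacuo; then 2, Cu(OTf)2 (2 mol %), L (4 mol %), toluene, −30 °C; then MeI, HMPA, −30 → 0 °C; aqueous work-up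
Reagents that add atoms: iodomethane, CI
Why: The salt-free β-zincio acetal 4 (hydroboration, then boron–zinc exchange) is a propanal homoenolate equivalent, so copper/phosphoramidite asymmetric conjugate addition joins the enone β-carbon to a carbon that is itself a β-carbonyl (normally electrophilic) position; enantioface-selective delivery desymmetrises 2 and sets C5 as S, and the zinc enolate is C-methylated in the same flask (the C6 configuration is irrelevant because C6 is re-enolised in step 2).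

Step 2
Reactants: 6 (5S,6S)-5-(3,3-diethoxypropyl)-4,4-dimethoxy-6-methylcyclohex-2-en-1-one
Product: 9 (5S,6S)-5-(3,3-diethoxypropyl)-6-ethenyl-4,4-dimethoxy-6-methylcyclohex-2-en-1-one, via lithium dienolate 7 (not isolated), via sulfoxide adduct 8 (not isolated)
Conditions: LiN(iPr)2, THF, −78 °C; PhS(O)CH=CH2, −78 → −20 °C; H2O; crude in toluene, CaCO3, 110 °C
Reagents that add atoms: phenyl vinyl sulfoxide, C=CS(=O)c1ccccc1
Why: Only C6 can be deprotonated (the other α-carbon is vinylic), and the cross-conjugated dienolate undergoes Michael addition to the vinyl sulfoxide (a vinyl cation equivalent) anti to the pseudoaxial C5 side chain, which sets the quaternary centre as 6S; thermal syn-elimination of the sulfoxide then gives the vinyl group.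

Step 3
Reactants: 9 (5S,6S)-5-(3,3-diethoxypropyl)-6-ethenyl-4,4-dimethoxy-6-methylcyclohex-2-en-1-one
Product: 10 (2S,3S)-3-(3,3-diethoxypropyl)-2-ethenyl-4,4-dimethoxy-2-methylcyclohexan-1-one
Conditions: K[(sec-Bu)3BH] (1.05 equiv), THF, −78 °C; H2O
Reagents that add atoms: none
Why: Conjugate (1,4) hydride reduction of the β-unsubstituted cyclohexenone by the bulky trialkylborohydride (1,2-attack is blocked by the α-quaternary carbon) gives the enolate, which is protonated on quench, while the isolated vinyl group and both acetals are untouched.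

Step 4
Reactants: 10 (2S,3S)-3-(3,3-diethoxypropyl)-2-ethenyl-4,4-dimethoxy-2-methylcyclohexan-1-one
Product: 11 (1S,2S,3S)-3-(3,3-diethoxypropyl)-2-ethenyl-4,4-dimethoxy-1,2-dimethylcyclohexan-1-ol
Conditions: MeLi, CeCl3 (gives MeCeCl2), THF, −78 °C; H2O
Reagents that add atoms: methyllithium, [Li]C
Why: 1,2-Addition of the weakly basic organocerium reagent to the hindered ketone occurs on the face anti to the C2 methyl and the C3 side chain (in either chair one of them blocks the other face), giving the 1S tertiary alcohol with OH cis to both.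

Step 5
Reactants: 12 1,1-diethoxybut-2-yne
Product: 13 2-(prop-1-yn-1-yl)-1,3-dithiane
Conditions: HS(CH2)3SH, BF3·OEt2, CH2Cl2, 0 °C
Reagents that add atoms: propane-1,3-dithiol, SCCCS
Why: Lewis-acid transthioacetalisation turns the acetal into the 1,3-dithiane, the masked acyl anion of but-2-ynal (Corey–Seebach reagent).

Step 6
Reactants: 13 2-(prop-1-yn-1-yl)-1,3-dithiane; 14 (2E)-1-bromo-3,7-dimethylocta-2,6-diene (geranyl bromide)
Product: 16 2-[(2E)-3,7-dimethylocta-2,6-dien-1-yl]-2-(prop-1-yn-1-yl)-1,3-dithiane, via lithiodithiane 15 (not isolated)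
Conditions: n-BuLi, THF, −78 → −30 °C; then 14, −78 → 0 °C
Reagents that add atoms: none
Why: Corey–Seebach acyl-anion alkylation: the sulfur-stabilised carbanion attacks the primary allylic bromide by SN2 at C2 of the dithiane with the E-alkene intact, which avoids the α/γ problem of a geranyl nucleophile and the unstable β,γ-unsaturated aldehyde.

Step 7
Reactants: 16 2-[(2E)-3,7-dimethylocta-2,6-dien-1-yl]-2-(prop-1-yn-1-yl)-1,3-dithiane
Product: 17 (6E)-7,11-dimethyldodeca-6,10-dien-2-yn-4-one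
Conditions: MeI, CaCO3, MeCN/H2O (4:1), 40 °C
Reagents that add atoms: water, O
Why: Alkylative dithiane hydrolysis under buffered, near-neutral conditions releases the ynone without moving the β,γ-double bond into conjugation.

Step 8
Reactants: 17 (6E)-7,11-dimethyldodeca-6,10-dien-2-yn-4-one
Product: 18 (4R,6E)-7,11-dimethyldodeca-6,10-dien-2-yn-4-ol
Conditions: Ru[(R,R)-TsNCHPhCHPhNH](p-cymene) (0.5 mol %), i-PrOH, 25 °C
Reagents that add atoms: none
Why: Noyori asymmetric transfer hydrogenation differentiates alkynyl from alkyl very well, and the (R,R)-catalyst gives the R propargylic alcohol under base-free conditions that do not isomerise the skipped enone.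

Step 9
Reactants: 18 (4R,6E)-7,11-dimethyldodeca-6,10-dien-2-yn-4-ol
Product: 20 (2E,4R,6E)-2-iodo-7,11-dimethyldodeca-2,6,10-trien-4-ol, via alkenylzirconocene 19 (not isolated)
Conditions: Cp2Zr(H)Cl (2.3 equiv), THF, 0 → 40 °C; I2, 0 °C; aqueous work-up
Reagents that add atoms: iodine, II
Why: Syn-hydrozirconation puts zirconium on the less hindered, methyl-bearing alkyne carbon (excess reagent equilibrates the regioisomers) and iodinolysis proceeds with retention, so iodine ends trans to the carbinol carbon (E).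

Step 10
Reactants: 11 (1S,2S,3S)-3-(3,3-diethoxypropyl)-2-ethenyl-4,4-dimethoxy-1,2-dimethylcyclohexan-1-ol; 20 (2E,4R,6E)-2-iodo-7,11-dimethyldodeca-2,6,10-trien-4-ol
Product: 22 (3E,5R,7E)-1-[(1S,2S,6S)-6-(3,3-diethoxypropyl)-2-hydroxy-5,5-dimethoxy-1,2-dimethylcyclohexyl]-3,8,12-trimethyltrideca-3,7,11-trien-5-ol, via alkylborane 21 (not isolated)
Conditions: 11, 9-BBN-H (2.2 equiv), THF, 25 → 50 °C; then 20, Pd(dppf)Cl2 (5 mol %), AsPh3, Cs2CO3, DMF/H2O, 25 °C
Reagents that add atoms: none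
Why: 9-BBN-H hydroborates the only alkene of 11 at its terminal carbon, and the B-alkyl Suzuki–Miyaura coupling joins C(sp3) to C(sp2) with retention of the vinyl iodide geometry while tolerating the free hydroxyls.

Step 11
Reactants: 22 (3E,5R,7E)-1-[(1S,2S,6S)-6-(3,3-diethoxypropyl)-2-hydroxy-5,5-dimethoxy-1,2-dimethylcyclohexyl]-3,8,12-trimethyltrideca-3,7,11-trien-5-ol
Product: 23 3-[(1S,2S,3S)-3-hydroxy-2-[(3E,5R,7E)-5-hydroxy-3,8,12-trimethyltrideca-3,7,11-trien-1-yl]-2,3-dimethyl-6-oxocyclohexyl]propanal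
Conditions: AcOH/THF/H2O (3:1:1), 25 °C; used at once
Reagents that add atoms: water, O
Why: Mild acid hydrolysis cleaves both acyclic acetals (dimethyl ketal and diethyl acetal) under conditions too weak to ionise the allylic alcohol, epimerise the α-carbon of the new ketone or touch the trisubstituted alkenes.

Step 12
Reactants: 23 3-[(1S,2S,3S)-3-hydroxy-2-[(3E,5R,7E)-5-hydroxy-3,8,12-trimethyltrideca-3,7,11-trien-1-yl]-2,3-dimethyl-6-oxocyclohexyl]propanal
Product: 24 (2S,3S,4S)-4-hydroxy-3-[(3E,5R,7E)-5-hydroxy-3,8,12-trimethyltrideca-3,7,11-trien-1-yl]-2-(3-hydroxypropyl)-3,4-dimethylcyclohexan-1-one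
Conditions: NaBH4, MeOH/CH2Cl2 (1:1), −78 °C
Reagents that add atoms: none
Why: Chemoselective borohydride reduction: at low temperature the unhindered aldehyde is reduced far faster than the α-branched ring ketone.

Step 13
Reactants: 24 (2S,3S,4S)-4-hydroxy-3-[(3E,5R,7E)-5-hydroxy-3,8,12-trimethyltrideca-3,7,11-trien-1-yl]-2-(3-hydroxypropyl)-3,4-dimethylcyclohexan-1-one
Product: 25 (2S,3S,4S)-2-[3-(tert-butyldimethylsilyloxy)propyl]-3-[(3E,5R,7E)-5-(tert-butyldimethylsilyloxy)-3,8,12-trimethyltrideca-3,7,11-trien-1-yl]-4-hydroxy-3,4-dimethylcyclohexan-1-one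
Conditions: TBSCl (2.5 equiv), imidazole, DMF, 25 °C
Reagents that add atoms: tert-butyldimethylsilyl chloride, CC(C)(C)[Si](C)(C)Cl
Why: Silyl ether formation on the primary and the secondary hydroxyl only; the hindered tertiary alcohol does not react with TBSCl/imidazole.

Step 14
Reactants: 25 (2S,3S,4S)-2-[3-(tert-butyldimethylsilyloxy)propyl]-3-[(3E,5R,7E)-5-(tert-butyldimethylsilyloxy)-3,8,12-trimethyltrideca-3,7,11-trien-1-yl]-4-hydroxy-3,4-dimethylcyclohexan-1-one
Product: 26 (2S,3S,4S)-2-[3-(tert-butyldimethylsilyloxy)propyl]-3-[(3E,5R,7E)-5-(tert-butyldimethylsilyloxy)-3,8,12-trimethyltrideca-3,7,11-trien-1-yl]-3,4-dimethyl-1-(prop-1-en-2-yl)cyclohexane-1,4-diol (either C1 epimer)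
Conditions: CH2=C(CH3)MgBr (4 equiv), CeCl3, THF, −78 → 0 °C; H2O
Reagents that add atoms: isopropenylmagnesium bromide, C=C(C)[Mg]Br
Why: Organocerium 1,2-addition suppresses enolisation of the hindered ketone (one equivalent is spent on the free tertiary OH), and the new carbinol configuration does not matter because that carbon becomes sp2 in step 15.

Step 15
Reactants: 26 (2S,3S,4S)-2-[3-(tert-butyldimethylsilyloxy)propyl]-3-[(3E,5R,7E)-5-(tert-butyldimethylsilyloxy)-3,8,12-trimethyltrideca-3,7,11-trien-1-yl]-3,4-dimethyl-1-(prop-1-en-2-yl)cyclohexane-1,4-diol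
Product: 27 (2E)-2-[(2R,3S,4S)-2-[3-(tert-butyldimethylsilyloxy)propyl]-3-[(3E,5R,7E)-5-(tert-butyldimethylsilyloxy)-3,8,12-trimethyltrideca-3,7,11-trien-1-yl]-4-hydroxy-3,4-dimethylcyclohexylidene]propanal
Conditions: C5H5NH[CrO3Cl] (pyridinium chlorochromate), NaOAc, 4 Å molecular sieves, CH2Cl2, 25 °C
Reagents that add atoms: pyridinium chlorochromate, [O-][Cr](=O)(=O)Cl.c1cc[nH+]cc1
Why: Babler–Dauben oxidative 1,3-transposition: the tertiary allylic chromate ester undergoes a [3,3] shift through a chair transition state with the more substituted ring branch pseudo-equatorial, so that branch ends cis to the methyl group and the CH2O–Cr terminus, oxidised in situ to CHO, ends cis to the ring CH2 (E-enal); an E/Z mixture is possible and the isomers are separated by chromatography.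

Step 16
Reactants: 27 (2E)-2-[(2R,3S,4S)-2-[3-(tert-butyldimethylsilyloxy)propyl]-3-[(3E,5R,7E)-5-(tert-butyldimethylsilyloxy)-3,8,12-trimethyltrideca-3,7,11-trien-1-yl]-4-hydroxy-3,4-dimethylcyclohexylidene]propanal
Product: 28 (2E)-2-[(2R,3S,4S)-4-hydroxy-3-[(3E,5R,7E)-5-hydroxy-3,8,12-trimethyltrideca-3,7,11-trien-1-yl]-2-(3-hydroxypropyl)-3,4-dimethylcyclohexylidene]propanal (CNP0417035.1)
Conditions: HF·pyridine, pyridine, THF, 0 → 25 °C
Reagents that add atoms: none
Why: Fluoride cleavage of both silyl ethers under buffered, non-basic conditions that neither deconjugate or isomerise the enal (acidic γ-hydrogens) nor ionise the allylic alcohol.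

## Compound list

1 | 3,3-diethoxyprop-1-ene (acrolein diethyl acetal) | C=CC(OCC)OCC | starting material
2 | 4,4-dimethoxycyclohexa-2,5-dien-1-one | COC1(OC)C=CC(=O)C=C1 | starting material
3 | (3,3-diethoxypropyl)diethylborane | CCOC(OCC)CCB(CC)CC | intermediate
4 | bis(3,3-diethoxypropyl)zinc | CCOC(OCC)CC[Zn]CCC(OCC)OCC | intermediate
5 | (3,3-diethoxypropyl)zinc (3S)-3-(3,3-diethoxypropyl)-4,4-dimethoxycyclohexa-1,5-dien-1-olate | CCOC(OCC)CC[Zn]OC1=C[C@H](CCC(OCC)OCC)C(OC)(OC)C=C1 | intermediate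
6 | (5S,6S)-5-(3,3-diethoxypropyl)-4,4-dimethoxy-6-methylcyclohex-2-en-1-one | C[C@H]1[C@H](CCC(OCC)OCC)C(OC)(OC)C=CC1=O | intermediate
7 | lithium (3S)-3-(3,3-diethoxypropyl)-4,4-dimethoxy-2-methylcyclohexa-1,5-dien-1-olate | [Li]OC1=C(C)[C@H](CCC(OCC)OCC)C(OC)(OC)C=C1 | intermediate
8 | (5S,6S)-5-(3,3-diethoxypropyl)-4,4-dimethoxy-6-methyl-6-[2-(phenylsulfinyl)ethyl]cyclohex-2-en-1-one (both sulfur epimers) | O=S(CC[C@@]1(C)[C@H](CCC(OCC)OCC)C(OC)(OC)C=CC1=O)c1ccccc1 | intermediate
9 | (5S,6S)-5-(3,3-diethoxypropyl)-6-ethenyl-4,4-dimethoxy-6-methylcyclohex-2-en-1-one | C=C[C@@]1(C)[C@H](CCC(OCC)OCC)C(OC)(OC)C=CC1=O | intermediate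
10 | (2S,3S)-3-(3,3-diethoxypropyl)-2-ethenyl-4,4-dimethoxy-2-methylcyclohexan-1-one | C=C[C@@]1(C)[C@H](CCC(OCC)OCC)C(OC)(OC)CCC1=O | intermediate
11 | (1S,2S,3S)-3-(3,3-diethoxypropyl)-2-ethenyl-4,4-dimethoxy-1,2-dimethylcyclohexan-1-ol | C=C[C@@]1(C)[C@H](CCC(OCC)OCC)C(OC)(OC)CC[C@]1(C)O | intermediate
12 | 1,1-diethoxybut-2-yne | CC#CC(OCC)OCC | starting material
13 | 2-(prop-1-yn-1-yl)-1,3-dithiane | CC#CC1SCCCS1 | intermediate
14 | (2E)-1-bromo-3,7-dimethylocta-2,6-diene (geranyl bromide) | CC(C)=CCC/C(C)=C/CBr | starting material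
15 | 2-lithio-2-(prop-1-yn-1-yl)-1,3-dithiane | [Li]C1(C#CC)SCCCS1 | intermediate
16 | 2-[(2E)-3,7-dimethylocta-2,6-dien-1-yl]-2-(prop-1-yn-1-yl)-1,3-dithiane | CC(C)=CCC/C(C)=C/CC1(C#CC)SCCCS1 | intermediate
17 | (6E)-7,11-dimethyldodeca-6,10-dien-2-yn-4-one | CC(C)=CCC/C(C)=C/CC(=O)C#CC | intermediate
18 | (4R,6E)-7,11-dimethyldodeca-6,10-dien-2-yn-4-ol | CC(C)=CCC/C(C)=C/C[C@@H](O)C#CC | intermediate
19 | [(2E,4R,6E)-4-{[chloridobis(cyclopentadienyl)zirconio]oxy}-7,11-dimethyldodeca-2,6,10-trien-2-yl]chloridobis(cyclopentadienyl)zirconium | CC(C)=CCC/C(C)=C/C[C@@H](O[Zr](Cl)(C1C=CC=C1)C1C=CC=C1)/C=C(\C)[Zr](Cl)(C1C=CC=C1)C1C=CC=C1 | intermediate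
20 | (2E,4R,6E)-2-iodo-7,11-dimethyldodeca-2,6,10-trien-4-ol | CC(C)=CCC/C(C)=C/C[C@@H](O)/C=C(\C)I | intermediate
21 | 9-{2-[(1S,2S,6S)-6-(3,3-diethoxypropyl)-2-hydroxy-5,5-dimethoxy-1,2-dimethylcyclohexyl]ethyl}-9-borabicyclo[3.3.1]nonane | C(C[C@@]1(C)[C@H](CCC(OCC)OCC)C(OC)(OC)CC[C@]1(C)O)B1C2CCCC1CCC2 | intermediate
22 | (3E,5R,7E)-1-[(1S,2S,6S)-6-(3,3-diethoxypropyl)-2-hydroxy-5,5-dimethoxy-1,2-dimethylcyclohexyl]-3,8,12-trimethyltrideca-3,7,11-trien-5-ol | CC(C)=CCC/C(C)=C/C[C@@H](O)/C=C(\C)CC[C@@]1(C)[C@H](CCC(OCC)OCC)C(OC)(OC)CC[C@]1(C)O | intermediate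
23 | 3-[(1S,2S,3S)-3-hydroxy-2-[(3E,5R,7E)-5-hydroxy-3,8,12-trimethyltrideca-3,7,11-trien-1-yl]-2,3-dimethyl-6-oxocyclohexyl]propanal | CC(C)=CCC/C(C)=C/C[C@@H](O)/C=C(\C)CC[C@@]1(C)[C@H](CCC=O)C(=O)CC[C@]1(C)O | intermediate
24 | (2S,3S,4S)-4-hydroxy-3-[(3E,5R,7E)-5-hydroxy-3,8,12-trimethyltrideca-3,7,11-trien-1-yl]-2-(3-hydroxypropyl)-3,4-dimethylcyclohexan-1-one | CC(C)=CCC/C(C)=C/C[C@@H](O)/C=C(\C)CC[C@@]1(C)[C@H](CCCO)C(=O)CC[C@]1(C)O | intermediate
25 | (2S,3S,4S)-2-[3-(tert-butyldimethylsilyloxy)propyl]-3-[(3E,5R,7E)-5-(tert-butyldimethylsilyloxy)-3,8,12-trimethyltrideca-3,7,11-trien-1-yl]-4-hydroxy-3,4-dimethylcyclohexan-1-one | CC(C)=CCC/C(C)=C/C[C@@H](O[Si](C)(C)C(C)(C)C)/C=C(\C)CC[C@@]1(C)[C@H](CCCO[Si](C)(C)C(C)(C)C)C(=O)CC[C@]1(C)O | intermediate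
26 | (2S,3S,4S)-2-[3-(tert-butyldimethylsilyloxy)propyl]-3-[(3E,5R,7E)-5-(tert-butyldimethylsilyloxy)-3,8,12-trimethyltrideca-3,7,11-trien-1-yl]-3,4-dimethyl-1-(prop-1-en-2-yl)cyclohexane-1,4-diol (C1 configuration not controlled, removed in step 15) | CC(C)=CCC/C(C)=C/C[C@@H](O[Si](C)(C)C(C)(C)C)/C=C(\C)CC[C@@]1(C)[C@H](CCCO[Si](C)(C)C(C)(C)C)C(O)(C(C)=C)CC[C@]1(C)O | intermediate
27 | (2E)-2-[(2R,3S,4S)-2-[3-(tert-butyldimethylsilyloxy)propyl]-3-[(3E,5R,7E)-5-(tert-butyldimethylsilyloxy)-3,8,12-trimethyltrideca-3,7,11-trien-1-yl]-4-hydroxy-3,4-dimethylcyclohexylidene]propanal | CC(C)=CCC/C(C)=C/C[C@@H](O[Si](C)(C)C(C)(C)C)/C=C(\C)CC[C@@]1(C)[C@H](CCCO[Si](C)(C)C(C)(C)C)/C(=C(\C)C=O)CC[C@]1(C)O | intermediate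
28 | (2E)-2-[(2R,3S,4S)-4-hydroxy-3-[(3E,5R,7E)-5-hydroxy-3,8,12-trimethyltrideca-3,7,11-trien-1-yl]-2-(3-hydroxypropyl)-3,4-dimethylcyclohexylidene]propanal | CC(C)=CCC/C(C)=C/C[C@@H](O)/C=C(\C)CC[C@@]1(C)[C@H](CCCO)/C(=C(\C)C=O)CC[C@]1(C)O | target

## Step count and risks

Total: 16 steps. Longest linear sequence: 12 steps (steps 5–9, then 10–16); the ring branch (steps 1–4, then 10–16) is 11.

Most likely to fail, with fallbacks:

Step 1. The acetal-bearing zinc reagent has not been tried on this dienone, and zinc enolates are sluggish towards MeI. The fallback sets out from 2 (with 4 made as before) and returns at 6. The conjugate addition is run without MeI and quenched with aqueous NH4Cl, and the enone (5S)-5-(3,3-diethoxypropyl)-4,4-dimethoxycyclohex-2-en-1-one F1 is isolated. LiN(iPr)2 (THF, −78 °C) can deprotonate it only at C6 and gives lithium (3S)-3-(3,3-diethoxypropyl)-4,4-dimethoxycyclohexa-1,5-dien-1-olate F2, which MeI methylates to 6. The enantio-determining event is unchanged; the methylation becomes an ordinary lithium-enolate alkylation.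

Step 2. Michael addition of a fully substituted enolate to the vinyl sulfoxide may be reversible or low-yielding. The fallback sets out from 6 and returns at 9. The lithium dienolate 7 is added to acetaldehyde at −78 °C (aldol addition, same facial bias) to give (5S,6R)-5-(3,3-diethoxypropyl)-6-(1-hydroxyethyl)-4,4-dimethoxy-6-methylcyclohex-2-en-1-one F3 (either carbinol epimer). Syn-dehydration with the Burgess reagent, for which only the methyl group offers β-hydrogens, then gives 9.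

Step 15. The chair preference in the [3,3] shift may be small, so much of the wrong enal isomer could form. The fallback sets out from 26 and returns at 27. The unwanted isomer (2Z)-2-[(2R,3S,4S)-2-[3-(tert-butyldimethylsilyloxy)propyl]-3-[(3E,5R,7E)-5-(tert-butyldimethylsilyloxy)-3,8,12-trimethyltrideca-3,7,11-trien-1-yl]-4-hydroxy-3,4-dimethylcyclohexylidene]propanal F4 is separated and re-equilibrated with a catalytic amount of I2 under visible light (reversible iodine-atom addition to the enal). The mixture is re-chromatographed and F4 recycled until it is consumed as 27.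

Further compounds
F1 | step 1 | (5S)-5-(3,3-diethoxypropyl)-4,4-dimethoxycyclohex-2-en-1-one | O=C1C[C@H](CCC(OCC)OCC)C(OC)(OC)C=C1
F2 | step 1 | lithium (3S)-3-(3,3-diethoxypropyl)-4,4-dimethoxycyclohexa-1,5-dien-1-olate | [Li]OC1=C[C@H](CCC(OCC)OCC)C(OC)(OC)C=C1
F3 | step 2 | (5S,6R)-5-(3,3-diethoxypropyl)-6-(1-hydroxyethyl)-4,4-dimethoxy-6-methylcyclohex-2-en-1-one | CC(O)[C@@]1(C)[C@H](CCC(OCC)OCC)C(OC)(OC)C=CC1=O
F4 | step 15 | (2Z)-2-[(2R,3S,4S)-2-[3-(tert-butyldimethylsilyloxy)propyl]-3-[(3E,5R,7E)-5-(tert-butyldimethylsilyloxy)-3,8,12-trimethyltrideca-3,7,11-trien-1-yl]-4-hydroxy-3,4-dimethylcyclohexylidene]propanal | CC(C)=CCC/C(C)=C/C[C@@H](O[Si](C)(C)C(C)(C)C)/C=C(\C)CC[C@@]1(C)[C@H](CCCO[Si](C)(C)C(C)(C)C)/C(=C(/C)C=O)CC[C@]1(C)O
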